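**Retrosynthetic overview**
- Ring B (the pyran) is closed last: one carbon (C1) is condensed onto the γ-CH2 of an ynenone and the resulting enol oxygen adds 6-endo to the alkyne.
- The enyne acid side chain is attached by Sonogashira coupling to the vinylogous acyl triflate of a cyclohexane-1,3-dione (ring A).
- Ring A is made by ring expansion of a γ-acetyl-γ-butyrolactone: the five-membered lactone becomes the six-membered carbocycle (key step).
- The lactone comes from a catalytic enantioselective aldol–lactonisation of a succinic half-ester with butane-2,3-dione, which sets C7 and C8.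
- The ester alcohol is made from (S)-1-bromo-2-methylbutane. Ring order: lactone, then ring A, then ring B.

Assumption: all five starting materials, including the enynoic acid used in step 7, are taken as catalogue compounds.

**Step 1**
Reactants: 1 (S)-1-bromo-2-methylbutane; 2 N-methoxy-N-methylacetamide
Product: 4 (S)-4-methylhexan-2-one, via Grignard reagent 3 (not isolated)
Conditions: Mg, THF, 40 °C; then 2, 0 °C to rt; 1 M HCl
Reagents that add atoms: none
Why: Weinreb ketone synthesis stops at the ketone through the chelated tetrahedral adduct, and the stereocentre of 1 is β to magnesium and is not touched.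

**Step 2**
Reactants: 4 (S)-4-methylhexan-2-one
Product: 5 (2S,4S)-4-methylhexan-2-ol
Conditions: alcohol dehydrogenase ADH-A (Rhodococcus ruber), NAD+ (cat.), i-PrOH, phosphate buffer pH 7.5, 30 °C
Reagents that add atoms: none
Why: The Prelog-selective dehydrogenase delivers hydride to the re face of the methyl ketone, which sets 2S under catalyst control while 4S is carried over from 1 (biocatalytic transfer hydrogenation).

**Step 3**
Reactants: 5 (2S,4S)-4-methylhexan-2-ol; 6 succinic anhydride
Product: 7 4-{[(2S,4S)-4-methylhexan-2-yl]oxy}-4-oxobutanoic acid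
Conditions: DMAP (10 mol %), Et3N, CH2Cl2, rt
Reagents that add atoms: none
Why: DMAP-catalysed alcoholysis of the cyclic anhydride gives the half-ester without touching either stereocentre (nucleophilic acyl substitution).

**Step 4**
Reactants: 7 4-{[(2S,4S)-4-methylhexan-2-yl]oxy}-4-oxobutanoic acid; 8 butane-2,3-dione
Product: 11 (2S,4S)-4-methylhexan-2-yl (2R,3R)-2-acetyl-2-methyl-5-oxooxolane-3-carboxylate, via bis-silyl ketene acetal 9 (not isolated), via silylated aldol adduct 10 (not isolated)
Conditions: LiN(i-Pr)2 (2.2 equiv), Me3SiCl, THF, −78 °C, volatiles removed, pentane filtration; then 8 (3 equiv), Cu(OSO2CF3)2 (10 mol %), (R,R)-t-Bu-box (11 mol %), THF, −78 °C; then 1 M HCl, rt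
Reagents that add atoms: none
Why: The half-ester dianion enolises α to the ester and its silyl ketene acetal adds to diketone 8 held as a five-membered chelate on the divalent copper bis(oxazoline) complex, whose tert-butyl groups leave one carbonyl face open, so that 7R is set by the catalyst and 8R by the syn-selective open transition state before acid closes the γ-lactone (Evans-type enantioselective Mukaiyama aldol, then lactonisation).

**Step 5**
Reactants: 11 (2S,4S)-4-methylhexan-2-yl (2R,3R)-2-acetyl-2-methyl-5-oxooxolane-3-carboxylate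
Product: 13 (2S,4S)-4-methylhexan-2-yl (1R,2R)-2-hydroxy-2-methyl-3,5-dioxocyclohexane-1-carboxylate, via bridged lithium alkoxide 12 (not isolated)
Conditions: LiN(SiMe3)2 (1.1 equiv), THF, −78 to 23 °C; AcOH
Reagents that add atoms: none
Why: Proposed new method: the kinetic lithium enolate of the acetyl group adds to the lactone carbonyl to give bridged alkoxide 12, whose ring C–O bond then breaks to release the tertiary alkoxide and the cyclohexane-1,3-dione, so the five-membered lactone is expanded to the six-membered carbocycle with both stereocentres kept and with irreversible 1,3-dionate formation as driving force; the closest known reaction types are the intramolecular Claisen (Dieckmann) condensation and the base isomerisation of enol lactones to cyclic 1,3-diones.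

**Step 6**
Reactants: 13 (2S,4S)-4-methylhexan-2-yl (1R,2R)-2-hydroxy-2-methyl-3,5-dioxocyclohexane-1-carboxylate
Product: 14 (2S,4S)-4-methylhexan-2-yl (1R,2R)-2-hydroxy-2-methyl-3-oxo-5-{[(trifluoromethyl)sulfonyl]oxy}cyclohex-4-ene-1-carboxylate
Conditions: (CF3SO2)2O (1.05 equiv), 2,6-lutidine, CH2Cl2, −78 °C
Reagents that add atoms: trifluoromethanesulfonic anhydride O=S(=O)(OS(=O)(=O)C(F)(F)F)C(F)(F)F
Why: O-sulfonylation of the 1,3-dione enolate takes place at the oxygen remote from the quaternary, hydrogen-bonded carbinol centre, which gives the vinylogous acyl triflate and keeps the ketone next to the tertiary alcohol (enol triflate formation).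

**Step 7**
Reactants: 14 (2S,4S)-4-methylhexan-2-yl (1R,2R)-2-hydroxy-2-methyl-3-oxo-5-{[(trifluoromethyl)sulfonyl]oxy}cyclohex-4-ene-1-carboxylate; 15 (E)-pent-2-en-4-ynoic acid
Product: 16 (E)-5-[(4R,5R)-4-hydroxy-4-methyl-5-({[(2S,4S)-4-methylhexan-2-yl]oxy}carbonyl)-3-oxocyclohex-1-en-1-yl]pent-2-en-4-ynoic acid
Conditions: PdCl2(PPh3)2 (5 mol %), CuI (10 mol %), i-Pr2NEt, THF, rt
Reagents that add atoms: none
Why: Sonogashira coupling of the electron-poor vinyl triflate with the terminal alkyne runs at room temperature, keeps the E-alkene and carries the acid as its ammonium salt.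

**Step 8**
Reactants: 16 (E)-5-[(4R,5R)-4-hydroxy-4-methyl-5-({[(2S,4S)-4-methylhexan-2-yl]oxy}carbonyl)-3-oxocyclohex-1-en-1-yl]pent-2-en-4-ynoic acid
Product: 19 (E)-3-[(7R,8R)-7-hydroxy-7-methyl-8-({[(2S,4S)-4-methylhexan-2-yl]oxy}carbonyl)-6-oxo-7,8-dihydro-6H-isochromen-3-yl]prop-2-enoic acid, via enaminone 17 (not isolated), via hydroxymethylene enol 18 (not isolated)
Conditions: t-BuOCH(NMe2)2 (2.5 equiv), toluene, 60 °C; then AcOH/H2O, THF, 40 °C
Reagents that add atoms: tert-butoxybis(dimethylamino)methane CN(C)C(OC(C)(C)C)N(C)C; water O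
Why: Bredereck's reagent condenses with the only acidic methylene (the γ-CH2 of the ynenone, the α′-position being quaternary), hydrolysis unmasks enol 18, and its oxygen adds to the δ-carbon of the ynenone in a 6-endo-dig oxa-Michael cyclisation that forms ring B, while C8 stays in its thermodynamically preferred configuration trans to the C7 methyl (aminomethylenation, then conjugate-addition cycloisomerisation).

**Compound list**
1 | (S)-1-bromo-2-methylbutane | CC[C@H](C)CBr | starting material
2 | N-methoxy-N-methylacetamide | CC(=O)N(C)OC | starting material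
3 | (S)-2-methylbutylmagnesium bromide | CC[C@H](C)C[Mg]Br | intermediate
4 | (S)-4-methylhexan-2-one | CC[C@H](C)CC(C)=O | intermediate
5 | (2S,4S)-4-methylhexan-2-ol | CC[C@H](C)C[C@H](C)O | intermediate
6 | succinic anhydride | O=C1CCC(=O)O1 | starting material
7 | 4-{[(2S,4S)-4-methylhexan-2-yl]oxy}-4-oxobutanoic acid | CC[C@H](C)C[C@H](C)OC(=O)CCC(=O)O | intermediate
8 | butane-2,3-dione | CC(=O)C(C)=O | starting material
9 | trimethylsilyl 4-{[(2S,4S)-4-methylhexan-2-yl]oxy}-4-[(trimethylsilyl)oxy]but-3-enoate | CC[C@H](C)C[C@H](C)OC(O[Si](C)(C)C)=CCC(=O)O[Si](C)(C)C | intermediate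
10 | trimethylsilyl (3R,4R)-4-methyl-3-({[(2S,4S)-4-methylhexan-2-yl]oxy}carbonyl)-5-oxo-4-[(trimethylsilyl)oxy]hexanoate | CC[C@H](C)C[C@H](C)OC(=O)[C@H](CC(=O)O[Si](C)(C)C)[C@@](C)(O[Si](C)(C)C)C(C)=O | intermediate
11 | (2S,4S)-4-methylhexan-2-yl (2R,3R)-2-acetyl-2-methyl-5-oxooxolane-3-carboxylate | CC[C@H](C)C[C@H](C)OC(=O)[C@@H]1CC(=O)O[C@@]1(C)C(C)=O | intermediate
12 | lithium (1R,2R,4S)-1-methyl-2-({[(2S,4S)-4-methylhexan-2-yl]oxy}carbonyl)-6-oxo-7-oxabicyclo[2.2.1]heptan-4-olate | [Li+].CC[C@H](C)C[C@H](C)OC(=O)[C@@H]1C[C@@]2([O-])CC(=O)[C@]1(C)O2 | intermediate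
13 | (2S,4S)-4-methylhexan-2-yl (1R,2R)-2-hydroxy-2-methyl-3,5-dioxocyclohexane-1-carboxylate | CC[C@H](C)C[C@H](C)OC(=O)[C@@H]1CC(=O)CC(=O)[C@]1(C)O | intermediate
14 | (2S,4S)-4-methylhexan-2-yl (1R,2R)-2-hydroxy-2-methyl-3-oxo-5-{[(trifluoromethyl)sulfonyl]oxy}cyclohex-4-ene-1-carboxylate | CC[C@H](C)C[C@H](C)OC(=O)[C@@H]1CC(OS(=O)(=O)C(F)(F)F)=CC(=O)[C@]1(C)O | intermediate
15 | (E)-pent-2-en-4-ynoic acid | C#C/C=C/C(=O)O | starting material
16 | (E)-5-[(4R,5R)-4-hydroxy-4-methyl-5-({[(2S,4S)-4-methylhexan-2-yl]oxy}carbonyl)-3-oxocyclohex-1-en-1-yl]pent-2-en-4-ynoic acid | CC[C@H](C)C[C@H](C)OC(=O)[C@@H]1CC(C#C/C=C/C(=O)O)=CC(=O)[C@]1(C)O | intermediate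
17 | (E)-5-[(4R,5R)-6-[(dimethylamino)methylidene]-4-hydroxy-4-methyl-5-({[(2S,4S)-4-methylhexan-2-yl]oxy}carbonyl)-3-oxocyclohex-1-en-1-yl]pent-2-en-4-ynoic acid | CC[C@H](C)C[C@H](C)OC(=O)[C@@H]1C(=CN(C)C)C(C#C/C=C/C(=O)O)=CC(=O)[C@]1(C)O | intermediate
18 | (E)-5-[(4R,5R)-4-hydroxy-6-(hydroxymethylidene)-4-methyl-5-({[(2S,4S)-4-methylhexan-2-yl]oxy}carbonyl)-3-oxocyclohex-1-en-1-yl]pent-2-en-4-ynoic acid | CC[C@H](C)C[C@H](C)OC(=O)[C@@H]1C(=CO)C(C#C/C=C/C(=O)O)=CC(=O)[C@]1(C)O | intermediate
19 | (E)-3-[(7R,8R)-7-hydroxy-7-methyl-8-({[(2S,4S)-4-methylhexan-2-yl]oxy}carbonyl)-6-oxo-7,8-dihydro-6H-isochromen-3-yl]prop-2-enoic acid | CC[C@H](C)C[C@H](C)OC(=O)[C@@H]1C2=COC(/C=C/C(=O)O)=CC2=CC(=O)[C@]1(C)O | target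

**Step count and risks**
Total steps: 8. Longest linear sequence: 8 (1 to 19; 2, 6, 8 and 15 enter as bought materials).

The three steps most likely to fail are steps 4, 5 and 8.

Step 4 (ester-derived, α-branched silyl ketene acetal in the copper-catalysed diketone aldol). If 9 reacts slowly or with poor selectivity, the thioester nucleophile class documented for this catalyst is used instead. The fallback sets out from 6: the anhydride is opened with 2-methylpropane-2-thiol to 4-(tert-butylsulfanyl)-4-oxobutanoic acid F1, which LiN(i-Pr)2 and Me3SiCl convert into trimethylsilyl 4-(tert-butylsulfanyl)-4-[(trimethylsilyl)oxy]but-3-enoate F2. The aldol with 8 under the catalyst of step 4 gives trimethylsilyl (3R,4R)-3-[(tert-butylsulfanyl)carbonyl]-4-methyl-5-oxo-4-[(trimethylsilyl)oxy]hexanoate F3, and acid closes it to S-tert-butyl (2R,3R)-2-acetyl-2-methyl-5-oxooxolane-3-carbothioate F4. Silver-promoted thioester-to-ester exchange with alcohol 5 (AgOCOCF3, CH2Cl2) then gives 11, where the route is rejoined.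

Step 5 (the proposed ring expansion, which must pass through a strained bridged adduct and competes with eliminative opening of the lactone). The fallback uses the textbook open-chain Claisen route to cyclohexane-1,3-diones and sets out from 10. Instead of acid work-up, the silyl ester of 10 is cleaved with methanol and the acid methylated with Me3SiCHN2 to methyl (3R,4R)-4-methyl-3-({[(2S,4S)-4-methylhexan-2-yl]oxy}carbonyl)-5-oxo-4-[(trimethylsilyl)oxy]hexanoate F5. KOC(CH3)3 in THF condenses the methyl ketone onto the methyl ester to give (2S,4S)-4-methylhexan-2-yl (1R,2R)-2-methyl-3,5-dioxo-2-[(trimethylsilyl)oxy]cyclohexane-1-carboxylate F6, and citric acid in methanol removes the silyl ether to return to the route at 13.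

Step 8 (γ-selectivity of the aminomethylenation, and possible addition of dimethylamine to the ynenoate). The fallback introduces the carbon stepwise by known vinylogous chemistry and sets out from 16. Et3SiOSO2CF3 and Et3N give triethylsilyl (E)-5-[(3R,4R)-4-methyl-3-({[(2S,4S)-4-methylhexan-2-yl]oxy}carbonyl)-4,5-bis[(triethylsilyl)oxy]cyclohexa-1,5-dien-1-yl]pent-2-en-4-ynoate F7. (Chloromethylene)dimethyliminium chloride attacks the γ-terminus of this silyl dienol ether (vinylogous Vilsmeier formylation), and work-up with aqueous HF–pyridine gives 18, now isolated. Gold triacetate Au(OCOCH3)3 (5 mol %, trivalent gold) in wet 1,2-dichloroethane then effects the 6-endo cycloisomerisation known for o-alkynyl aldehydes in azaphilone synthesis and returns to the route at 19.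

**Further compounds**
F1 | step 4 | 4-(tert-butylsulfanyl)-4-oxobutanoic acid | CC(C)(C)SC(=O)CCC(=O)O
F2 | step 4 | trimethylsilyl 4-(tert-butylsulfanyl)-4-[(trimethylsilyl)oxy]but-3-enoate | CC(C)(C)SC(O[Si](C)(C)C)=CCC(=O)O[Si](C)(C)C
F3 | step 4 | trimethylsilyl (3R,4R)-3-[(tert-butylsulfanyl)carbonyl]-4-methyl-5-oxo-4-[(trimethylsilyl)oxy]hexanoate | CC(C)(C)SC(=O)[C@H](CC(=O)O[Si](C)(C)C)[C@@](C)(O[Si](C)(C)C)C(C)=O
F4 | step 4 | S-tert-butyl (2R,3R)-2-acetyl-2-methyl-5-oxooxolane-3-carbothioate | CC(C)(C)SC(=O)[C@@H]1CC(=O)O[C@@]1(C)C(C)=O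
F5 | step 5 | methyl (3R,4R)-4-methyl-3-({[(2S,4S)-4-methylhexan-2-yl]oxy}carbonyl)-5-oxo-4-[(trimethylsilyl)oxy]hexanoate | CC[C@H](C)C[C@H](C)OC(=O)[C@H](CC(=O)OC)[C@@](C)(O[Si](C)(C)C)C(C)=O
F6 | step 5 | (2S,4S)-4-methylhexan-2-yl (1R,2R)-2-methyl-3,5-dioxo-2-[(trimethylsilyl)oxy]cyclohexane-1-carboxylate | CC[C@H](C)C[C@H](C)OC(=O)[C@@H]1CC(=O)CC(=O)[C@]1(C)O[Si](C)(C)C
F7 | step 8 | triethylsilyl (E)-5-[(3R,4R)-4-methyl-3-({[(2S,4S)-4-methylhexan-2-yl]oxy}carbonyl)-4,5-bis[(triethylsilyl)oxy]cyclohexa-1,5-dien-1-yl]pent-2-en-4-ynoate | CC[C@H](C)C[C@H](C)OC(=O)[C@@H]1C=C(C#C/C=C/C(=O)O[Si](CC)(CC)CC)C=C(O[Si](CC)(CC)CC)[C@]1(C)O[Si](CC)(CC)CC
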